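**Assumptions**
- Propiovanillone, 4-bromo-2-methoxyphenol, 4-bromo-2,6-dimethoxyphenol and 2,3-dimethylmaleic anhydride are commercial.
- The (DHQD)2AQN sense is assumed to give the (2R,3S) hemiester made in Step 2. If the opposite hemiester forms, use the pseudoenantiomer (DHQ)2AQN.
- The cinchona-derived catalyst in Step 11 is assumed to be the pseudoenantiomer that gives the (S)-aryl ether. The sense must be confirmed experimentally.

## Retrosynthetic overview
1. Remove the two aryl silyl ethers last. The C7'–ArB bond is made by Negishi coupling of the primary alkylzinc from the (2S,3S)-4-iodo-2,3-dimethylbutyl-guaiacol fragment with an aryl bromide that already carries the threo ArO–CH(Me)–CH(OH)Ar'' unit.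
2. That aryl bromide comes from racemic α-bromo-propiovanillone (silyl-protected) and 4-bromo-2,6-dimethoxyphenol. An enantioconvergent O-alkylation sets C8'' and an (S)-CBS reduction sets C7''.
3. The (R*,S*)-2,3-dimethylbutane core comes from meso cis-2,3-dimethylsuccinic anhydride. Cinchona-catalysed desymmetrisation sets C8 and C8'. Lactone formation and bromide opening then differentiate the two chain ends.
4. The only ring made is the transient γ-lactone, which is formed and opened again. All three arenes enter intact.

## Route

**Step 1**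
Reactants: **1** 2,3-dimethylmaleic anhydride
Product: **2** cis-(meso)-2,3-dimethylsuccinic anhydride
Conditions: H2 (4 atm), 10% Pd/C, EtOAc, rt
Reagents that add atoms: none
Why: Syn hydrogenation of the tetrasubstituted alkene delivers the cis (meso) anhydride, which has the (R*,S*) relationship required at C8/C8'.

**Step 2**
Reactants: **2**
Product: **3** (2R,3S)-4-methoxy-2,3-dimethyl-4-oxobutanoic acid
Conditions: (DHQD)2AQN (10 mol %), MeOH (10 equiv), MTBE, –20 °C
Reagents that add atoms: methanol, CO
Why: In this cinchona-alkaloid-catalysed desymmetrising alcoholysis of a meso anhydride, catalyst-bound methanol opens one enantiotopic carbonyl and sets C8 and C8' together, which is the first stereo-defining step.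

**Step 3**
Reactants: **3**
Product: **4** (3S,4R)-3,4-dimethyloxolan-2-one (cis-γ-lactone)
Conditions: BH3·SMe2, THF, 0 °C to rt; then cat. TsOH, CH2Cl2, rt
Reagents that add atoms: none
Why: Borane reduces the carboxylic acid chemoselectively over the methyl ester, and the resulting γ-hydroxy ester lactonises with loss of MeOH, which marks the former acid end as CH2–O while C8 and C8' are untouched.

**Step 4**
Reactants: **4**
Product: **5** methyl (2S,3R)-4-bromo-2,3-dimethylbutanoate
Conditions: AcBr, MeOH, 0 to 55 °C
Reagents that add atoms: acetyl bromide, CC(=O)Br; methanol, CO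
Why: HBr generated from AcBr and MeOH opens the lactone by SN2 at the primary CH2–O carbon, as in the HBr/ROH opening of γ-butyrolactone, so the two chain ends become CH2Br and CO2Me with no stereocentre involved.

**Step 5**
Reactants: **6** 4-bromo-2-methoxyphenol
Product: **7** tert-butyl(4-bromo-2-methoxyphenoxy)dimethylsilane
Conditions: TBSCl, imidazole, DMF, rt
Reagents that add atoms: tert-butyldimethylsilyl chloride, CC(C)(C)[Si](C)(C)Cl
Why: Standard silylation of the phenol so that it survives the organometallic steps.

**Step 6**
Reactants: **5** methyl (2S,3R)-4-bromo-2,3-dimethylbutanoate; **7** aryl bromide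
Product: **8** methyl (2S,3S)-4-[4-(TBSO)-3-methoxyphenyl]-2,3-dimethylbutanoate
Conditions: (i) Zn dust, LiCl, I2 (cat.), DMA, 60 °C; (ii) **7**, Pd(OAc)2/CPhos, THF, rt
Reagents that add atoms: none
Why: Negishi coupling of the ester-bearing primary alkylzinc with the aryl bromide forms the C7–ArA bond, and the stereocentres are two bonds from the reacting carbon so they are not affected.

**Step 7**
Reactants: **8**
Product: **9** (2S,3S)-4-[4-(TBSO)-3-methoxyphenyl]-2,3-dimethylbutan-1-ol
Conditions: DIBAL-H (2.5 equiv), CH2Cl2, –78 to 0 °C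
Reagents that add atoms: none
Why: DIBAL reduces the ester to the primary alcohol without epimerising the α-centre, because no free aldehyde or enolate is formed.

**Step 8**
Reactants: **9**
Product: **10** tert-butyl{4-[(2S,3S)-4-iodo-2,3-dimethylbutyl]-2-methoxyphenoxy}dimethylsilane
Conditions: PPh3, I2, imidazole, CH2Cl2, 0 °C to rt
Reagents that add atoms: iodine, II
Why: Appel iodination converts the primary alcohol to the iodide by SN2 at CH2 and does not touch either stereocentre.

**Step 9**
Reactants: **11** propiovanillone, 1-(4-hydroxy-3-methoxyphenyl)propan-1-one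
Product: **12** 1-[4-(TBSO)-3-methoxyphenyl]propan-1-one
Conditions: TBSCl, imidazole, DMF, rt
Reagents that add atoms: tert-butyldimethylsilyl chloride, CC(C)(C)[Si](C)(C)Cl
Why: Silyl protection of the phenol prevents self-alkylation in the later O-alkylation.

**Step 10**
Reactants: **12**
Product: **13** (±)-2-bromo-1-[4-(TBSO)-3-methoxyphenyl]propan-1-one
Conditions: PTAB (1.0 equiv), THF, 0 °C to rt, short reaction time
Reagents that add atoms: phenyltrimethylammonium tribromide (PTAB), C[N+](C)(C)c1ccccc1.[Br-].BrBr (tribromide written as bromide plus Br2)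
Why: This is a selective mono-α-bromination of the aryl ketone under mild conditions that leave the aryl TBS ether intact, and the product is racemic at C8''.

**Step 11**
Reactants: **13** (±)-α-bromoketone; **14** 4-bromo-2,6-dimethoxyphenol
Product: **15** (S)-2-(4-bromo-2,6-dimethoxyphenoxy)-1-[4-(TBSO)-3-methoxyphenyl]propan-1-one
Conditions: N-(9-anthracenylmethyl)cinchonidinium or -cinchoninium bromide (10 mol %, whichever delivers the (S)-ether), solid K2CO3, PhMe/CH2Cl2 (4:1), –20 °C, 48 h
Reagents that add atoms: none
Why: Proposed new method: enantioconvergent (dynamic kinetic asymmetric) Williamson O-alkylation of a racemic α-bromoketone with a hindered phenoxide under chiral phase-transfer catalysis; the α-bromoketone racemises rapidly by Br⁻/R4N⁺Br⁻ exchange and enolisation, and the chiral ammonium phenoxide ion pair reacts faster with one bromide enantiomer by SN2 with inversion, so both enantiomers funnel to the (S)-ether and set C8'' (closest known reaction type: asymmetric phase-transfer alkylation and enantioconvergent α-substitution of α-halocarbonyls with N, S and C nucleophiles).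

**Step 12**
Reactants: **15**
Product: **16** (1S,2S)-2-(4-bromo-2,6-dimethoxyphenoxy)-1-[4-(TBSO)-3-methoxyphenyl]propan-1-ol
Conditions: (S)-Me-CBS (20 mol %), BH3·SMe2, THF, –20 °C; MeOH quench
Reagents that add atoms: none
Why: In this Corey–Bakshi–Shibata reduction the (S)-catalyst delivers hydride to the face that gives the (S)-carbinol, where the alkyl carbon outranks the aryl group, and this matches the polar Felkin–Anh bias of the (8''S)-α-aryloxy ketone, giving the threo (7''S,8''S) product.

**Step 13**
Reactants: **10** alkyl iodide; **16** aryl bromide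
Product: **17** bis-TBS ether of the target
Conditions: (i) Zn dust, LiCl, TMSCl/BrCH2CH2Br (cat.), THF, 50 °C; (ii) **16** (1 equiv), Pd(OAc)2/CPhos, THF/PhMe, rt (organozinc 1.5–2 equiv)
Reagents that add atoms: none
Why: Negishi coupling of the primary alkylzinc with the aryl bromide forms the C7'–ArB bond, CPhos suppresses β-hydride isomerisation, and the excess organozinc covers some loss to the free hindered secondary alcohol.

**Step 14**
Reactants: **17**
Product: **18** target
Conditions: TBAF (3 equiv), AcOH (3 equiv), THF, 0 °C to rt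
Reagents that add atoms: none
Why: Fluoride cleaves both aryl TBS ethers, the AcOH buffer prevents base-mediated side reactions of the β-aryloxy benzylic alcohol, and no stereocentre is affected.

## Compound list
1 | 2,3-dimethylmaleic anhydride | CC1=C(C)C(=O)OC1=O | starting material
2 | cis-(meso)-2,3-dimethylsuccinic anhydride | O=C1OC(=O)[C@H](C)[C@@H]1C | intermediate
3 | (2R,3S)-4-methoxy-2,3-dimethyl-4-oxobutanoic acid | OC(=O)[C@H](C)[C@H](C)C(=O)OC | intermediate
4 | (3S,4R)-3,4-dimethyloxolan-2-one | O1C[C@H](C)[C@H](C)C1=O | intermediate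
5 | methyl (2S,3R)-4-bromo-2,3-dimethylbutanoate | BrC[C@H](C)[C@H](C)C(=O)OC | intermediate
6 | 4-bromo-2-methoxyphenol | COc1cc(Br)ccc1O | starting material
7 | tert-butyl(4-bromo-2-methoxyphenoxy)dimethylsilane | COc1cc(Br)ccc1O[Si](C)(C)C(C)(C)C | intermediate
8 | methyl (2S,3S)-4-[4-(TBSO)-3-methoxyphenyl]-2,3-dimethylbutanoate | COc1cc(C[C@H](C)[C@H](C)C(=O)OC)ccc1O[Si](C)(C)C(C)(C)C | intermediate
9 | (2S,3S)-4-[4-(TBSO)-3-methoxyphenyl]-2,3-dimethylbutan-1-ol | COc1cc(C[C@H](C)[C@H](C)CO)ccc1O[Si](C)(C)C(C)(C)C | intermediate
10 | tert-butyl{4-[(2S,3S)-4-iodo-2,3-dimethylbutyl]-2-methoxyphenoxy}dimethylsilane | COc1cc(C[C@H](C)[C@H](C)CI)ccc1O[Si](C)(C)C(C)(C)C | intermediate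
11 | 1-(4-hydroxy-3-methoxyphenyl)propan-1-one (propiovanillone) | CCC(=O)c1ccc(O)c(OC)c1 | starting material
12 | 1-[4-(TBSO)-3-methoxyphenyl]propan-1-one | CCC(=O)c1ccc(O[Si](C)(C)C(C)(C)C)c(OC)c1 | intermediate
13 | (±)-2-bromo-1-[4-(TBSO)-3-methoxyphenyl]propan-1-one | CC(Br)C(=O)c1ccc(O[Si](C)(C)C(C)(C)C)c(OC)c1 | intermediate
14 | 4-bromo-2,6-dimethoxyphenol | COc1cc(Br)cc(OC)c1O | starting material
15 | (S)-2-(4-bromo-2,6-dimethoxyphenoxy)-1-[4-(TBSO)-3-methoxyphenyl]propan-1-one | COc1cc(C(=O)[C@H](C)Oc2c(OC)cc(Br)cc2OC)ccc1O[Si](C)(C)C(C)(C)C | intermediate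
16 | (1S,2S)-2-(4-bromo-2,6-dimethoxyphenoxy)-1-[4-(TBSO)-3-methoxyphenyl]propan-1-ol | COc1cc(Br)cc(OC)c1O[C@@H](C)[C@@H](O)c1ccc(O[Si](C)(C)C(C)(C)C)c(OC)c1 | intermediate
17 | bis-TBS ether of the target | COc1cc(C[C@H](C)[C@H](C)Cc2cc(OC)c(O[C@@H](C)[C@@H](O)c3ccc(O[Si](C)(C)C(C)(C)C)c(OC)c3)c(OC)c2)ccc1O[Si](C)(C)C(C)(C)C | intermediate
18 | (+)-(7''S,8S,8'R,8''S)-4,4''-dihydroxy-3,3',3'',5'-tetramethoxy-4',8''-oxy-8,8'-sesquineolignan-7''-ol | COc1cc(C[C@H](C)[C@H](C)Cc2cc(OC)c(O[C@@H](C)[C@@H](O)c3ccc(O)c(OC)c3)c(OC)c2)ccc1O | target

## Totals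
- Total steps: 14, counting the Step 5, 9 and 10 preparations.
- Longest linear sequence: 9 steps (Steps 1, 2, 3, 4, 6, 7, 8, 13, 14).

## Three steps most likely to fail
1. **Step 11 (proposed new method).** The enantioconvergent phase-transfer O-alkylation may give low ee, C-alkylation, elimination to the aryl vinyl ketone, or product epimerisation under base.
   - Fallback: make the Z-silyl enol ether of **12**, convert it to the (R)-α-hydroxy ketone by Shi fructose-derived-ketone/Oxone epoxidation, then Mitsunobu inversion with **14** gives **15**.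
2. **Step 12.** The (S)-CBS reduction may give poor diastereoselectivity because the α-aryloxy group competes for boron and the aryl/alkyl size difference is small.
   - Fallback: substrate-controlled polar-Felkin reduction of the enantioenriched ketone **15** with L-Selectride in THF at –78 °C, which should also give the (7''S,8''S) isomer, or KRED enzymatic reduction.
3. **Step 13.** The β-branched alkylzinc coupling with an aryl bromide bearing a free secondary alcohol may suffer protonolysis or isomerisation.
   - Fallback: reverse the polarity by converting **16** to its aryl-Bpin (B2pin2, Pd) and coupling it with iodide **10** by Ni-catalysed alkyl–aryl Suzuki coupling.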